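**Retrosynthetic overview**
1. Target ⇐ bis-lactone 26: the less hindered 6,19-lactone is taken to the C6 lactol acetate, the C15 ketone comes from allylic oxidation next to the C16=C17 methylene, and two silyl ethers are removed last.
2. Ring D ⇐ 5-exo vinyl-radical closure C16→C13 from a C8 propargyl group; ring C ⇐ aldol condensation C12→C13 of a C11 methyl ketone with a C13 aldehyde; C9 and C8 are set on the spiro 7,20-lactone by conjugate addition and two enolate alkylations.
3. 7,20-Lactone (C8=C9) ⇐ the C20 alcohol and the C9 aldehyde on C10 plus Ph3P=C=C=O.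
4. Ring A and the 6,19-lactone ⇐ intramolecular Diels–Alder reaction through the C19–O–C6 ester tether. The strategy rests on ring A carrying four contiguous stereocentres, C1 (carbinol), quaternary C10, C5 and quaternary C4, with C19 and C6 joined through oxygen in a cis-fused five-membered ring; three alkene geometries of an achiral triene encode all four.
5. Ring order: A with the 6,19-lactone (step 9), 7,20-lactone (step 11), C (step 16), D (step 19).

Key step: step 9

Assumption: the absolute sense of step 9 is assigned from the formyl C–H···O binding model of 2-substituted enals on the oxazaborolidinium cation; if the opposite sense is found, the catalyst from the enantiomeric amino alcohol is used.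
Remark: atom numbers are ent-kaurane numbers; 19 is drawn as its expected trans isomer, 25 is an E/Z mixture, and C6 in 27 and C15 in 29 are epimer mixtures of no consequence.

**Step 1**
Reactants: 1 malondialdehyde tetrabutylammonium salt
Product: 2 (E)-3-(tert-butyldimethylsilyloxy)prop-2-enal
Conditions: t-BuMe2SiCl, CH2Cl2, 0 °C → rt
Reagents that add atoms: tert-butyldimethylsilyl chloride, CC(C)(C)[Si](C)(C)Cl
Why: O-silylation of the delocalised enolate should give the vinylogous silyl formate with the E enol ether geometry that later defines C1.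

**Step 2**
Reactants: 2 (E)-3-(tert-butyldimethylsilyloxy)prop-2-enal; 3 ethyl 2-[bis(2,2,2-trifluoroethoxy)phosphoryl]propanoate
Product: 4 ethyl (2Z,4E)-5-(tert-butyldimethylsilyloxy)-2-methylpenta-2,4-dienoate
Conditions: KN(SiMe3)2, 18-crown-6, THF, −78 °C
Reagents that add atoms: none
Why: The Still–Gennari olefination (Z-selective Horner–Wadsworth–Emmons variant) should place the ester cis to the diene chain, so that the future C19 tether sits on the inside position of C4.

**Step 3**
Reactants: 4 ethyl (2Z,4E)-5-(tert-butyldimethylsilyloxy)-2-methylpenta-2,4-dienoate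
Product: 5 (2Z,4E)-5-(tert-butyldimethylsilyloxy)-2-methylpenta-2,4-dien-1-ol
Conditions: i-Bu2AlH, CH2Cl2, −78 °C; aq. potassium sodium tartrate
Reagents that add atoms: none
Why: Hydride 1,2-reduction of the ester gives the allylic alcohol without touching the silyl dienol ether or either alkene geometry.

**Step 4**
Reactants: 6 tert-butyl acetate; 7 2-(benzyloxy)acetyl chloride
Product: 8 tert-butyl 4-(benzyloxy)-3-oxobutanoate
Conditions: LiN(i-Pr)2 (2 equiv), THF, −78 °C; then 7; AcOH quench
Reagents that add atoms: none
Why: Claisen-type C-acylation of the lithium ester enolate by the acid chloride, the second equivalent of enolate taking up the acidic proton of the β-keto ester.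

**Step 5**
Reactants: 8 tert-butyl 4-(benzyloxy)-3-oxobutanoate
Product: 9 tert-butyl (E)-4-(benzyloxy)-3-(trifluoromethylsulfonyloxy)but-2-enoate
Conditions: (CF3SO2)2O, aq. Me4NOH, toluene, 0 °C
Reagents that add atoms: trifluoromethanesulfonic anhydride, O=S(=O)(OS(=O)(=O)C(F)(F)F)C(F)(F)F
Why: O-triflation of the β-keto ester enolate, in which the non-chelating ammonium counter-ion should favour the extended enolate and hence the E enol triflate (OTf trans to the ester).

**Step 6**
Reactants: 9 tert-butyl (E)-4-(benzyloxy)-3-(trifluoromethylsulfonyloxy)but-2-enoate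
Product: 10 tert-butyl (E)-4-(benzyloxy)-3-formylbut-2-enoate
Conditions: Pd(OAc)2 (3 mol %), Ph2P(CH2)3PPh2, CO/H2 (1:1, 10 bar), pyridine, DMF, 70 °C
Reagents that add atoms: carbon monoxide, [C-]#[O+]
Why: Palladium-catalysed reductive carbonylation (formylation) of the vinyl triflate proceeds with retention, and the isomer with formyl trans to the ester is also the thermodynamically preferred one.

**Step 7**
Reactants: 10 tert-butyl (E)-4-(benzyloxy)-3-formylbut-2-enoate
Product: 11 (E)-4-(benzyloxy)-3-formylbut-2-enoic acid
Conditions: CF3CO2H, CH2Cl2, 0 °C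
Reagents that add atoms: none
Why: Acidolysis of the tert-butyl ester frees the acid, which cannot close to a hydroxybutenolide because formyl and carboxyl are trans.

**Step 8**
Reactants: 5 (2Z,4E)-5-(tert-butyldimethylsilyloxy)-2-methylpenta-2,4-dien-1-ol; 11 (E)-4-(benzyloxy)-3-formylbut-2-enoic acid
Product: 12 (2Z,4E)-5-(tert-butyldimethylsilyloxy)-2-methylpenta-2,4-dien-1-yl (E)-4-(benzyloxy)-3-formylbut-2-enoate
Conditions: N,N'-dicyclohexylcarbodiimide, 4-(dimethylamino)pyridine (10 mol %), CH2Cl2, −20 °C; used at once
Reagents that add atoms: none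
Why: Steglich esterification under neutral conditions joins the acid-sensitive silyl dienol ether and the enal acid, and the cold work-up keeps the uncatalysed cyclisation of the triene from starting.

**Step 9**
Reactants: 12 (2Z,4E)-5-(tert-butyldimethylsilyloxy)-2-methylpenta-2,4-dien-1-yl (E)-4-(benzyloxy)-3-formylbut-2-enoate
Product: 13 ring A cyclohexene cis-fused to the 6,19-γ-lactone, with formyl (C9) and benzyloxymethyl (C20) on C10 and OTBS on C1
Conditions: (S)-3,3-diphenyl-1-(2-methylphenyl)tetrahydro-1H,3H-pyrrolo[1,2-c][1,3,2]oxazaborole (C24H24BNO, 20 mol %), (CF3SO2)2NH (18 mol %), CH2Cl2, −78 → −40 °C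
Reagents that add atoms: none
Why: The N-protonated oxazaborolidine binds the formyl oxygen of 12 (a better donor than the ester), and the activated 2-substituted enal should undergo a concerted, asynchronous [4+2] cycloaddition with the tethered 1-silyloxydiene, bond C4–C5 leading; the closest known reaction type is the oxazaborolidinium-catalysed Diels–Alder reaction of 2-substituted acroleins with 1-silyloxybutadienes, run here in the ester-tethered intramolecular mode of pentadienyl acrylates. Ring A closes as the cyclohexene of the cycloaddition (bonds C4–C5 and C1–C10), and the γ-lactone closes as the three-atom tether C19–O–C6 between diene terminus C4 and dienophile carbon C5 (1,3,8-nonatriene mode, five-membered ring fused at C4–C5). The Z geometry at C3=C4 puts the tether on the inside position of the diene, so only the transition state with C6 exo and the formyl group endo can be reached, which fixes the cis C4/C5 fusion; the E dienophile geometry puts C20 cis to C6 on C10; the E enol ether geometry together with the endo formyl group puts the C1 silyloxy group cis to C9. The step therefore needs only enantiofacial selectivity, which the chiral cation should supply by shielding one face of the bound enal, and the tether-enforced regiochemistry is the electronically matched one because the nucleophilic diene terminus C4 attacks the β-carbon C5 of the activated enal. Low temperature suppresses the uncatalysed background cyclisation and silyl transfer.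

**Step 10**
Reactants: 13 ring A cyclohexene cis-fused to the 6,19-γ-lactone
Product: 14 saturated ring A lactone with formyl (C9) and hydroxymethyl (C20) on C10
Conditions: H2 (1 atm), 10% Pd/C, EtOAc/EtOH, rt
Reagents that add atoms: none
Why: Heterogeneous hydrogenation saturates C2=C3 (no new stereocentre) and hydrogenolysis removes the benzyl ether in the same operation, while the neopentyl aldehyde and the silyl ether should survive.

**Step 11**
Reactants: 14 saturated ring A lactone with formyl (C9) and hydroxymethyl (C20) on C10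
Product: 16 spiro α,β-unsaturated 7,20-δ-lactone (C8=C9) on C10 of the ring A lactone, via ylide ester 15 (not isolated)
Conditions: Ph3P=C=C=O, toluene, rt → 100 °C
Reagents that add atoms: ketenylidenetriphenylphosphorane, O=C=C=P(c1ccccc1)(c1ccccc1)c1ccccc1
Why: The C20 alcohol adds across the ketene unit of the cumulated ylide to give the ester-stabilised ylide 15, whose intramolecular Wittig reaction with the C9 aldehyde closes the six-membered ring and can only give the ring Z alkene.

**Step 12**
Reactants: 16 spiro α,β-unsaturated 7,20-δ-lactone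
Product: 18 spiro δ-lactone with isopropenyl on C9, via silyl ketene acetal 17 (not isolated)
Conditions: CH2=C(CH3)MgBr, CuBr·SMe2 (20 mol %), Me3SiCl, THF, −78 → −30 °C; aq. NH4Cl
Reagents that add atoms: isopropenylmagnesium bromide, C=C(C)[Mg]Br
Why: Copper-catalysed conjugate addition with silyl trapping should deliver the isopropenyl group to C9 on the face syn to C1 and anti to the C10–C5 bond (Felkin-type), because the other face is blocked by C6, which leaves H9 next to C6 as in the target; aqueous work-up hydrolyses 17.

**Step 13**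
Reactants: 18 spiro δ-lactone with isopropenyl on C9
Product: 19 C8-allyl δ-lactone (allyl trans to isopropenyl)
Conditions: LiN(i-Pr)2, THF, −78 °C; allyl bromide, DMPU, −78 → −40 °C
Reagents that add atoms: allyl bromide, C=CCBr
Why: Alkylation of the lithium enolate of the δ-lactone (the C5–H of the γ-lactone lies between two quaternary carbons and is kinetically out of reach); the C8 configuration does not matter here because step 14 makes the centre planar again.

**Step 14**
Reactants: 19 C8-allyl δ-lactone
Product: 20 δ-lactone with quaternary C8 carrying allyl (cis to isopropenyl) and propargyl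
Conditions: LiN(i-Pr)2, THF, −78 → −40 °C; propargyl bromide
Reagents that add atoms: propargyl bromide, C#CCBr
Why: In this second enolate alkylation the electrophile should approach C8 anti to the C9 isopropenyl group and away from the axial C1 branch of ring A, so the allyl group (C14) ends cis to the isopropenyl group and the propargyl group (C15) trans, as the target requires.

**Step 15**
Reactants: 20 δ-lactone with quaternary C8 carrying allyl and propargyl
Product: 21 keto aldehyde (C11 methyl ketone on C9, C13 aldehyde on C14)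
Conditions: OsO4 (2 mol %), NaIO4, 2,6-lutidine, dioxane/H2O, rt
Reagents that add atoms: osmium tetroxide, O=[Os](=O)(=O)=O; sodium periodate, [Na+].[O-]I(=O)(=O)=O
Why: Lemieux–Johnson cleavage turns the isopropenyl group into the C11 methyl ketone and the allyl group into the C13 aldehyde in one operation, the terminal alkyne being inert to OsO4 under these conditions.

**Step 16**
Reactants: 21 keto aldehyde
Product: 22 ring C cyclohexenone (C11 ketone, C12=C13) cis-fused to the 7,20-lactone, propargyl on C8
Conditions: pyrrolidine (30 mol %), acetic acid (30 mol %), toluene, 50 °C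
Reagents that add atoms: none
Why: Enamine-mediated intramolecular aldol condensation of the 1,5-keto aldehyde, in which only the C12 methyl can reach C13 through a six-membered ring; the enolisable C9 should keep its configuration because its epimer would force C8 or C11 against C6.

**Step 17**
Reactants: 22 ring C cyclohexenone
Product: 23 C11 allylic alcohol (OH cis to C10 on ring C)
Conditions: NaBH4, CeCl3·7H2O, MeOH, −78 °C
Reagents that add atoms: none
Why: Luche 1,2-reduction, in which hydride should add to C11 anti to the pseudoaxial C9–C10 bond and so give the carbinol cis to C10 as in the target, neither lactone being reduced.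

**Step 18**
Reactants: 23 C11 allylic alcohol
Product: 24 C1,C11-bis(tert-butyldimethylsilyl) ether
Conditions: t-BuMe2SiOSO2CF3, 2,6-lutidine, CH2Cl2, −78 → 0 °C
Reagents that add atoms: tert-butyldimethylsilyl trifluoromethanesulfonate, CC(C)(C)[Si](C)(C)OS(=O)(=O)C(F)(F)F
Why: Silylation of the hindered secondary alcohol protects C11–OH during the later lactol acetylation and C15 oxidation.

**Step 19**
Reactants: 24 C1,C11-bis(tert-butyldimethylsilyl) ether
Product: 26 bicyclo[3.2.1]octane with C16=C17 methylene spanning rings C and D on the bis-lactone, via vinylstannane 25 (not isolated)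
Conditions: Bu3SnH, 2,2'-azobis(isobutyronitrile) (10 mol %), benzene, 80 °C; then pyridinium p-toluenesulfonate, CH2Cl2, rt
Reagents that add atoms: none
Why: Tin-mediated radical enyne cyclisation: the stannyl radical adds to the terminal alkyne carbon, the C16 vinyl radical closes 5-exo-trig on C13 from the only face the C15 tether can reach (so C13 follows from C8), and protodestannylation of 25 leaves the exocyclic methylene.

**Step 20**
Reactants: 26 bicyclo[3.2.1]octane bis-lactone
Product: 27 C6 lactol (6,19-hemiacetal)
Conditions: i-Bu2AlH (1.1 equiv), CH2Cl2, −78 °C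
Reagents that add atoms: none
Why: Partial reduction of a lactone to the lactol; the γ-lactone carbonyl is next to a tertiary CH, whereas the 7,20-lactone carbonyl is attached to the bridgehead quaternary C8 and is far more hindered, so the γ-lactone should react first.

**Step 21**
Reactants: 27 C6 lactol
Product: 28 C6 exo acetate (acetoxy trans to C10 on the tetrahydrofuran ring)
Conditions: Ac2O, pyridine, 4-(dimethylamino)pyridine (5 mol %), CH2Cl2, 0 °C
Reagents that add atoms: acetic anhydride, CC(=O)OC(C)=O
Why: Acetylation of the equilibrating lactol should take the more accessible exo hydroxyl, whose acetate is also the more stable anomer and has the C6 configuration of the target.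

**Step 22**
Reactants: 28 C6 exo acetate
Product: 29 C15 allylic alcohol
Conditions: SeO2 (30 mol %), t-BuOOH, CH2Cl2, rt
Reagents that add atoms: selenium dioxide, O=[Se]=O; tert-butyl hydroperoxide, CC(C)(C)OO
Why: Selenium dioxide allylic oxidation (ene reaction then [2,3]-shift) can only take C15, the one allylic CH2, because the other allylic carbon C13 is a bridgehead.

**Step 23**
Reactants: 29 C15 allylic alcohol
Product: 30 C1,C11-bis-silyl ether of the target
Conditions: Dess–Martin periodinane, NaHCO3, CH2Cl2, rt
Reagents that add atoms: none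
Why: Dess–Martin oxidation of the allylic alcohol gives the exo-methylene cyclopentanone under buffered conditions that spare the acetal acetate.

**Step 24**
Reactants: 30 C1,C11-bis-silyl ether of the target
Product: 31 target
Conditions: HF·pyridine, pyridine, THF, 0 °C → rt
Reagents that add atoms: none
Why: Buffered fluoride desilylation should remove both silyl ethers while leaving the acetal acetate, the lactone and the enone intact.

**Compound list**
1 | malondialdehyde tetrabutylammonium salt | CCCC[N+](CCCC)(CCCC)CCCC.[O-]/C=C/C=O | starting material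
2 | (E)-3-(tert-butyldimethylsilyloxy)prop-2-enal | CC(C)(C)[Si](C)(C)O/C=C/C=O | intermediate
3 | ethyl 2-[bis(2,2,2-trifluoroethoxy)phosphoryl]propanoate | CCOC(=O)C(C)P(=O)(OCC(F)(F)F)OCC(F)(F)F | starting material
4 | ethyl (2Z,4E)-5-(tert-butyldimethylsilyloxy)-2-methylpenta-2,4-dienoate | CCOC(=O)/C(C)=C\C=C\O[Si](C)(C)C(C)(C)C | intermediate
5 | (2Z,4E)-5-(tert-butyldimethylsilyloxy)-2-methylpenta-2,4-dien-1-ol | CC(C)(C)[Si](C)(C)O/C=C/C=C(/C)CO | intermediate
6 | tert-butyl acetate | CC(=O)OC(C)(C)C | starting material
7 | 2-(benzyloxy)acetyl chloride | O=C(Cl)COCc1ccccc1 | starting material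
8 | tert-butyl 4-(benzyloxy)-3-oxobutanoate | CC(C)(C)OC(=O)CC(=O)COCc1ccccc1 | intermediate
9 | tert-butyl (E)-4-(benzyloxy)-3-(trifluoromethylsulfonyloxy)but-2-enoate | CC(C)(C)OC(=O)/C=C(\COCc1ccccc1)OS(=O)(=O)C(F)(F)F | intermediate
10 | tert-butyl (E)-4-(benzyloxy)-3-formylbut-2-enoate | CC(C)(C)OC(=O)/C=C(\COCc1ccccc1)C=O | intermediate
11 | (E)-4-(benzyloxy)-3-formylbut-2-enoic acid | OC(=O)/C=C(\COCc1ccccc1)C=O | intermediate
12 | (2Z,4E)-5-(tert-butyldimethylsilyloxy)-2-methylpenta-2,4-dien-1-yl (E)-4-(benzyloxy)-3-formylbut-2-enoate (cycloaddition precursor) | CC(C)(C)[Si](C)(C)O/C=C/C=C(/C)COC(=O)/C=C(\COCc1ccccc1)C=O | intermediate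
13 | cycloadduct: ring A cyclohex-2-ene cis-fused at C4–C5 to the 6,19-γ-lactone; C19, C6 and C20 (CH2OBn) on one face, C9 (CHO), C1–OTBS and the C4 methyl on the other | O=C[C@]1(COCc2ccccc2)[C@H](O[Si](C)(C)C(C)(C)C)C=C[C@@]2(C)COC(=O)[C@H]21 | intermediate
14 | as 13 with C2–C3 saturated and C20 as free CH2OH | O=C[C@]1(CO)[C@H](O[Si](C)(C)C(C)(C)C)CC[C@@]2(C)COC(=O)[C@H]21 | intermediate
15 | (triphenylphosphoranylidene)acetate of 14 at O20 (not isolated) | O=C[C@]1(COC(=O)C=P(c2ccccc2)(c2ccccc2)c2ccccc2)[C@H](O[Si](C)(C)C(C)(C)C)CC[C@@]2(C)COC(=O)[C@H]21 | intermediate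
16 | spiro 5,6-dihydro-2H-pyran-2-one (C7 carbonyl, C8=C9, O20–C20) at C10 of the ring A γ-lactone | O=C1OC[C@@]2(C=C1)[C@H](O[Si](C)(C)C(C)(C)C)CC[C@@]3(C)COC(=O)[C@H]32 | intermediate
17 | trimethylsilyl ketene acetal of 18 (C7(OSiMe3)=C8; not isolated) | C[Si](C)(C)OC1=C[C@@H](C(C)=C)[C@]2(CO1)[C@H](O[Si](C)(C)C(C)(C)C)CC[C@@]3(C)COC(=O)[C@H]32 | intermediate
18 | spiro δ-lactone with isopropenyl on C9, cis to the C1 branch of ring A on the lactone ring | O=C1C[C@@H](C(C)=C)[C@]2(CO1)[C@H](O[Si](C)(C)C(C)(C)C)CC[C@@]3(C)COC(=O)[C@H]32 | intermediate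
19 | as 18 with allyl on C8, trans to the isopropenyl group | O=C1[C@H](CC=C)[C@@H](C(C)=C)[C@]2(CO1)[C@H](O[Si](C)(C)C(C)(C)C)CC[C@@]3(C)COC(=O)[C@H]32 | intermediate
20 | as 18 with quaternary C8: allyl (C14 unit) cis and propargyl (C15 unit) trans to the isopropenyl group | O=C1[C@](CC=C)(CC#C)[C@@H](C(C)=C)[C@]2(CO1)[C@H](O[Si](C)(C)C(C)(C)C)CC[C@@]3(C)COC(=O)[C@H]32 | intermediate
21 | keto aldehyde: acetyl on C9, 2-oxoethyl and propargyl on C8 | O=C1[C@](CC=O)(CC#C)[C@@H](C(C)=O)[C@]2(CO1)[C@H](O[Si](C)(C)C(C)(C)C)CC[C@@]3(C)COC(=O)[C@H]32 | intermediate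
22 | ring C cyclohex-2-enone (C11=O, C12=C13) cis-fused to the 7,20-lactone at C8–C9, propargyl on C8 | C#CC[C@]12CC=CC(=O)[C@H]1[C@]3(COC2=O)[C@H](O[Si](C)(C)C(C)(C)C)CC[C@@]4(C)COC(=O)[C@H]43 | intermediate
23 | C11 allylic alcohol, OH cis to C10 on ring C | C#CC[C@]12CC=C[C@@H](O)[C@H]1[C@]3(COC2=O)[C@H](O[Si](C)(C)C(C)(C)C)CC[C@@]4(C)COC(=O)[C@H]43 | intermediate
24 | C1,C11-bis(tert-butyldimethylsilyl) ether of 23 | C#CC[C@]12CC=C[C@@H](O[Si](C)(C)C(C)(C)C)[C@H]1[C@]3(COC2=O)[C@H](O[Si](C)(C)C(C)(C)C)CC[C@@]4(C)COC(=O)[C@H]43 | intermediate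
25 | C17 tributylstannyl derivative of 26 (vinylstannane, E/Z mixture; not isolated) | CCCC[Sn](CCCC)(CCCC)C=C1C[C@]23C[C@H]1C[C@@H](O[Si](C)(C)C(C)(C)C)[C@H]2[C@]1(COC3=O)[C@H](O[Si](C)(C)C(C)(C)C)CC[C@@]2(C)COC(=O)[C@H]21 | intermediate
26 | bis-lactone with complete skeleton: bicyclo[3.2.1]octane rings C and D with C16=C17 methylene, C15 as CH2, 7,20-lactone, 6,19-lactone, C1 and C11 OTBS | C=C1C[C@]23C[C@H]1C[C@@H](O[Si](C)(C)C(C)(C)C)[C@H]2[C@]1(COC3=O)[C@H](O[Si](C)(C)C(C)(C)C)CC[C@@]2(C)COC(=O)[C@H]21 | intermediate
27 | C6 lactol of 26 (6,19-hemiacetal, anomer mixture) | C=C1C[C@]23C[C@H]1C[C@@H](O[Si](C)(C)C(C)(C)C)[C@H]2[C@]1(COC3=O)[C@H](O[Si](C)(C)C(C)(C)C)CC[C@@]2(C)COC(O)[C@H]21 | intermediate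
28 | C6 exo acetate of 27 | C=C1C[C@]23C[C@H]1C[C@@H](O[Si](C)(C)C(C)(C)C)[C@H]2[C@]1(COC3=O)[C@H](O[Si](C)(C)C(C)(C)C)CC[C@@]2(C)CO[C@H](OC(C)=O)[C@H]21 | intermediate
29 | C15 allylic alcohol of 28 (C15 epimer mixture) | C=C1C(O)[C@]23C[C@H]1C[C@@H](O[Si](C)(C)C(C)(C)C)[C@H]2[C@]1(COC3=O)[C@H](O[Si](C)(C)C(C)(C)C)CC[C@@]2(C)CO[C@H](OC(C)=O)[C@H]21 | intermediate
30 | C1,C11-bis(tert-butyldimethylsilyl) ether of the target | C=C1C(=O)[C@]23C[C@H]1C[C@@H](O[Si](C)(C)C(C)(C)C)[C@H]2[C@]1(COC3=O)[C@H](O[Si](C)(C)C(C)(C)C)CC[C@@]2(C)CO[C@H](OC(C)=O)[C@H]21 | intermediate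
31 | target | C=C1C(=O)[C@]23C[C@H]1C[C@@H](O)[C@H]2[C@]1(COC3=O)[C@H](O)CC[C@@]2(C)CO[C@H](OC(C)=O)[C@H]21 | target

**Step count and risks**
Total steps: 24. Longest linear sequence: 21 steps (steps 4–24, from tert-butyl acetate and 2-(benzyloxy)acetyl chloride).

Three steps most likely to fail:

Step 9. The uncatalysed cyclisation of 12 may compete while the ester is prepared, the cation may bind the ester or the benzyl ether instead of the aldehyde, or the acid may cleave the silyl dienol ether; the result would be low enantiomeric excess or loss of the diene. Fallback: starting from 12, the triene is cyclised thermally (toluene, 2,6-di-tert-butyl-4-methylphenol, 70 °C). The alkene geometries fix the same relative configuration, so this gives 13 together with its mirror image, the enantiomeric adduct F1. The mixture is condensed with (1R,2R)-N,N'-dimethyl-1,2-diphenylethane-1,2-diamine (molecular sieves, CH2Cl2) to the imidazolidine of the wanted enantiomer F2 and the diastereomeric imidazolidine F3, which are separated by chromatography. Mild hydrolysis of F2 (dilute aq. HCl/Et2O) returns 13, where the route is rejoined.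

Step 12. Addition at the neopentyl β-carbon C9 may be slow, the Grignard reagent may attack a lactone carbonyl, or facial selectivity at C9 may be poor. Fallback: starting from 16, reversible Michael addition of nitroethane (1,8-diazabicyclo[5.4.0]undec-7-ene, MeCN) gives the nitro lactone F4. A Nef reaction (KOt-Bu, THF, −78 °C, then O3 and Me2S) gives the C11 methyl ketone F5, whose C9 is enolisable and is equilibrated with the same amidine base to the isomer that keeps H9 next to C6. Wittig methylenation of F5 (Ph3P=CH2, THF, 0 °C) gives 18, where the route is rejoined.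

Step 20. The hydride may also reduce the 7,20-lactone or take the γ-lactone past the lactol stage. Fallback: starting from 26, Me2AlN(OMe)Me (from AlMe3 and N,O-dimethylhydroxylamine hydrochloride, CH2Cl2) opens only the less hindered γ-lactone to the hydroxy N-methoxy-N-methylamide F6. The amide is reduced by i-Bu2AlH at −78 °C to a chelated hemiaminal that survives until work-up, and the aldehyde set free then closes with the C19 alcohol to lactol 27, where the route is rejoined.

**Further compounds**
F1 | step 9 | enantiomer of cycloadduct 13 | O=C[C@@]1(COCc2ccccc2)[C@@H](O[Si](C)(C)C(C)(C)C)C=C[C@]2(C)COC(=O)[C@@H]21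
F2 | step 9 | (4R,5R)-1,3-dimethyl-4,5-diphenylimidazolidine formed at C9 of 13 | CN1C(N(C)[C@H](c2ccccc2)[C@H]1c1ccccc1)[C@]1(COCc2ccccc2)[C@H](O[Si](C)(C)C(C)(C)C)C=C[C@@]2(C)COC(=O)[C@H]21
F3 | step 9 | (4R,5R)-1,3-dimethyl-4,5-diphenylimidazolidine formed at C9 of F1 | CN1C(N(C)[C@H](c2ccccc2)[C@H]1c1ccccc1)[C@@]1(COCc2ccccc2)[C@@H](O[Si](C)(C)C(C)(C)C)C=C[C@]2(C)COC(=O)[C@@H]21
F4 | step 12 | spiro δ-lactone with 1-nitroethyl on C9 | O=C1C[C@@H](C(C)[N+](=O)[O-])[C@]2(CO1)[C@H](O[Si](C)(C)C(C)(C)C)CC[C@@]3(C)COC(=O)[C@H]32
F5 | step 12 | spiro δ-lactone with acetyl on C9 | O=C1C[C@@H](C(C)=O)[C@]2(CO1)[C@H](O[Si](C)(C)C(C)(C)C)CC[C@@]3(C)COC(=O)[C@H]32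
F6 | step 20 | ring-opened 26: C19 alcohol and C6 N-methoxy-N-methylamide | C=C1C[C@]23C[C@H]1C[C@@H](O[Si](C)(C)C(C)(C)C)[C@H]2[C@]1(COC3=O)[C@H](O[Si](C)(C)C(C)(C)C)CC[C@@](C)(CO)[C@H]1C(=O)N(C)OC
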